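**Structural features**

The target is a 4-hydroxy-2H-pyran-2-one (O1, C2=O, C3, C4–OH, C5–CH3, C6–C2H5) joined through one methylene (C7) from C3 to C1' of a pentasubstituted benzene ring (C2' OMe, C3' H, C4' OH, C5' acyl, C6' OH). The arene is a 4-O-methyl acylphloroglucinol: the ketone is chelated by both flanking hydroxyls, and before C1' is substituted the two free ring carbons are equivalent. The only stereocentre is the α-carbon of the 2-methylbutanoyl group, (R) by CIP analysis of the given SMILES; it has no neighbouring stereocentre and, being α to an aryl ketone, can be lost by enolisation under strong acid, strong base or prolonged heating. Other fragile features are the electron-rich ring (oxidation), the acidic and ambident 4-hydroxypyranone, and the bis(β-oxyaryl)methane bridge, which can fragment by retro-Michael loss of a quinone-methide-type species. The real difficulty is to join two ambident carbon nucleophiles through a single carbon without homo-coupling and to assemble the fully substituted pyranone, all under conditions that spare the stereocentre. The key step exploits the five-atom path O(C6')–C6'–C1'–C7–C3–C2: the C6' phenol oxygen can hold the pyranone C2 carbonyl as a six-membered aryl lactone (a 3,4-dihydrocoumarin), and the remaining O1–C6(Et)=C5(Me) fragment is the enol of symmetrical pentan-3-one. The target is therefore treated as the ring-switched isomer of a 3-(β-ketoacyl)dihydrocoumarin, and the pyranone is the last ring to be made.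

**Logic of the disconnections**

16 ⇒ 15. The O1–C2 bond of the pyranone ring of 16 is cut and the C2 acyl carbon is re-attached to the oxygen on C6'. The cut is made there because that oxygen is placed for a six-membered aryl lactone. The gain is that the pyranone becomes an open 1,3-diketone hanging on a dihydrocoumarin, in which the C6' phenol is masked and the C2 carbonyl is activated as an aryl ester by the same bond. The forward step demands that the distal enol oxygen of 15 attacks the lactone carbonyl and that the aryloxide, not the enolate, leaves.

15 ⇒ 14 + 13. The C4–C5 bond (pyranone numbering) is cut, an acyl–enol carbon bond. The gain is large: C5, C6, O1 and both alkyl groups come from a symmetrical five-carbon ketone with no regiochemical question, and no free pyranone nucleophile is ever needed. The forward step demands C- rather than O-acylation of 13, reaction at the acyl chloride of 14 rather than at its lactone, and a medium that does not enolise the aryl ketone.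

14 ⇒ 11 and 13 ⇒ 12. The C–Cl bond of 14 and the O–Si bond of 13 are cut (functional-group changes). The demands are an acid activation that tolerates the chelated phenol of 11 and a simple enol silylation of 12.

11 ⇒ 10. The two C–H bonds at C3 and C4 of the lactone ring are removed to give the C3=C4 alkene. The reason is that the unsaturated acid 10 is the direct product of a classical condensation. The forward step demands a reduction that takes the doubly activated alkene and leaves the aryl ketone.

10 ⇒ 7 + 8 (through 9). The C3=C4 double bond and the lactone O–C2 bond are cut. The aldehyde 7 has only one hydroxyl next to the formyl carbon (the other neighbour is OMe), so the oxygen that forms the lactone, and is later released at C6', is fixed by structure. The gain is that C2, C3 and the carboxyl carbon come from 8 in one operation. The demand is condensation at a hindered, chelated aldehyde.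

7 ⇒ 5 (through 6). The C1'–C7 bond is cut with C7 at the aldehyde oxidation level. In 5 the two unsubstituted ring carbons are equivalent, so the bridge carbon enters without a regiochemical question, and as a formyl group it cannot bridge two arenes. The demand is that ring formylation outruns reaction at the phenol oxygens or at the ketone enol.

5 ⇒ 4. The O–CH3 bond is cut. The para hydroxyl of 4 is the only non-chelated and the most acidic one. The demand is mono-alkylation.

4 ⇒ 1 + 3, and 3 ⇒ 2. The aryl–C(=O) bond is cut. 1 is C3-symmetric, so one monoketone results, and the stereocentre comes from the chiral pool in 2. The demand is an acylation mild enough to avoid ketene formation from 3 and enolisation of the product.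

**Other disconnections considered**

Alternative 1: Cut both C–C bonds at C7. This is the route that comes to mind first. The forward key step is a three-component methylene bridging of 5, 6-ethyl-4-hydroxy-5-methyl-2H-pyran-2-one A1 and formaldehyde (or an iminium equivalent), through 6-ethyl-5-methyl-3-methylidene-2H-pyran-2,4(3H)-dione A2. On paper it is shorter. Its weakness is mechanistic: A2 is an unselective electrophile, and the more acidic A1 should intercept it to give the symmetrical bis-pyranone A3. Formaldehyde can equally bridge two molecules of 5, and all these Michael adducts can equilibrate by retro-Michael cleavage. A1 also has to be made separately. In the chosen plan the bridge carbon is fixed on the arene before any pyranone exists, and the pyranone is created already attached, so homo-coupling is excluded by construction.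

Alternative 2: Cut only C7–C3, with C7 arriving as a C-methyl group, as in the presumed biosynthesis of methylene-bridged phloroglucinols. The C-methyl ketone A4 would be dehydrogenated (DDQ or Ag2O) to the ortho-quinone methide A5, which A1 would capture. The bond formed is the same as in Alternative 1. The product has a doubly activated methylene and is more electron-rich than A4, so over-oxidation is to be expected. A4 requires acylation and hydroxyl differentiation on a less symmetrical methylphloroglucinol, and A1 is still needed. No step is saved.

Alternative 3: Cut the C5'–C(=O) bond last. The acyl-free diarylmethane A6 would be acylated with 3 (Friedel–Crafts or Fries) in the final step. A6 has two non-equivalent nucleophilic ring carbons (C3' and C5'), and its pyranone 4-OH is the most reactive acyl acceptor. A Lewis acid in the last step would act on the enolisable product and on the acid-labile bridge, with no later step to correct a loss of enantiopurity. The chosen plan introduces the acyl group first, on a C3-symmetric ring.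

Key step: step 7

Route in one sentence: the pyranone ring is made last by C-acylating the silyl enol ether of pentan-3-one with a 2-oxochromane-3-carbonyl chloride and letting the resulting diketo lactone switch rings.

Remark on the chemistry: (2R)-2-methylbutanoic acid is taken as a commercial enantiopure starting material; compounds 11, 14 and 15 are carried as mixtures of epimers at carbons that become sp2 in 16.

**Steps**

Step 1
Reactants: 1 benzene-1,3,5-triol (phloroglucinol); 2 (2R)-2-methylbutanoic acid
Product: 4 (2R)-2-methyl-1-(2,4,6-trihydroxyphenyl)butan-1-one, via acyl chloride 3 (not isolated)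
Conditions: 2, (COCl)2 (1.05 equiv), cat. DMF, CH2Cl2, 0 °C→rt; this solution added to 1, AlCl3 (3.5 equiv), CH2Cl2–MeNO2, 0 °C→rt; ice/1 M HCl
Reagents that add atoms: none
Why: Friedel–Crafts acylation of the C3-symmetric, very nucleophilic triol should give one monoketone because the first acyl group deactivates the ring; the stereocentre is bought in with 2 and only has to survive, so 3 is made under neutral conditions and the acylation is kept at or below room temperature to keep ketene formation from 3 and enolisation of the aluminium-chelated ketone slow.

Step 2
Reactants: 4 (2R)-2-methyl-1-(2,4,6-trihydroxyphenyl)butan-1-one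
Product: 5 (2R)-1-(2,6-dihydroxy-4-methoxyphenyl)-2-methylbutan-1-one
Conditions: Me2SO4 (1.0 equiv), K2CO3 (1.1 equiv), acetone, rt
Reagents that add atoms: dimethyl sulfate, COS(=O)(=O)OC
Why: Williamson-type O-methylation with one equivalent of electrophile should select the 4-OH, the most acidic and only non-chelated hydroxyl, while the two ortho hydroxyls are held in hydrogen bonds to the ketone; carbonate is too weak to enolise the ketone.

Step 3
Reactants: 5 (2R)-1-(2,6-dihydroxy-4-methoxyphenyl)-2-methylbutan-1-one
Product: 7 2,4-dihydroxy-6-methoxy-3-[(2R)-2-methylbutanoyl]benzaldehyde, via iminium chloride 6 (not isolated)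
Conditions: POCl3 (1.2 equiv), DMF (3 equiv), EtOAc, 0 °C→rt; then H2O, 40 °C
Reagents that add atoms: N,N-dimethylformamide, CN(C)C=O; water, O
Why: Vilsmeier–Haack formylation; the two free ring positions of 5 are equivalent, so only one aldehyde can form, and the iminium group of 6 deactivates the ring against a second attack; the α-branched ketone should enolise too slowly to compete as the nucleophile.

Step 4
Reactants: 7 2,4-dihydroxy-6-methoxy-3-[(2R)-2-methylbutanoyl]benzaldehyde; 8 2,2-dimethyl-1,3-dioxane-4,6-dione (Meldrum's acid)
Product: 10 7-hydroxy-5-methoxy-8-[(2R)-2-methylbutanoyl]-2-oxo-2H-chromene-3-carboxylic acid, via arylidene Meldrum's acid 9 (not isolated)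
Conditions: 8 (1.2 equiv), piperidine/AcOH (10 mol% each), EtOH, rt→50 °C
Reagents that add atoms: none
Why: Knoevenagel condensation followed by attack of the only hydroxyl next to the benzylidene carbon on a Meldrum's carbonyl with loss of acetone, the standard route from salicylaldehydes to coumarin-3-carboxylic acids; this fixes which oxygen is later released as the C6' phenol.

Step 5
Reactants: 10 7-hydroxy-5-methoxy-8-[(2R)-2-methylbutanoyl]-2-oxo-2H-chromene-3-carboxylic acid
Product: 11 (3RS)-7-hydroxy-5-methoxy-8-[(2R)-2-methylbutanoyl]-2-oxo-3,4-dihydro-2H-chromene-3-carboxylic acid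
Conditions: H2 (1 atm), 10% Pd/C, THF, rt
Reagents that add atoms: none
Why: Catalytic hydrogenation of the electron-poor, doubly activated C3=C4 bond should be much faster than any attack on the chelated aryl ketone; the new C3 centre forms without control and does not matter because C3 becomes sp2 in 16.

Step 6
Reactants: 12 pentan-3-one
Product: 13 (Z)-trimethyl(pent-2-en-3-yloxy)silane
Conditions: TMSOTf (1.05 equiv), Et3N (1.2 equiv), CH2Cl2, 0 °C; distil
Reagents that add atoms: trimethylsilyl trifluoromethanesulfonate, C[Si](C)(C)OS(=O)(=O)C(F)(F)F
Why: Soft enolisation and O-silylation of a symmetrical ketone gives a single regioisomeric silyl enol ether; the Z isomer should predominate, and the E/Z ratio is irrelevant because both isomers lead to the same diketone.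

Step 7
Reactants: 11 (3RS)-7-hydroxy-5-methoxy-8-[(2R)-2-methylbutanoyl]-2-oxo-3,4-dihydro-2H-chromene-3-carboxylic acid; 13 (Z)-trimethyl(pent-2-en-3-yloxy)silane
Product: 16 6-ethyl-4-hydroxy-3-{2,4-dihydroxy-6-methoxy-3-[(2R)-2-methylbutanoyl]benzyl}-5-methyl-2H-pyran-2-one, via acyl chloride 14 (not isolated), via diketo lactone 15 (not isolated)
Conditions: (i) (COCl)2 (1.1 equiv), cat. DMF, CH2Cl2, 0 °C→rt, evaporate; (ii) 13 (3 equiv), ZnCl2 (1.5 equiv), CH2Cl2–Et2O, 0 °C→rt; (iii) Et3N (5 equiv), rt→40 °C; 1 M HCl work-up
Reagents that add atoms: none
Why: Acid 11 is converted to acyl chloride 14, and Lewis-acid-assisted C-acylation of silyl enol ether 13 forms the C4–C5 bond and gives diketo lactone 15 (if 14 first loses HCl to its acylketene, C-attack of 13 and desilylation lead to the same compound). On addition of Et3N the enol oxygen of the distal ketone of 15 attacks the lactone carbonyl six atoms away (6-exo-trig acyl substitution), the tetrahedral intermediate expels the aryloxide, and the pyranone O1–C2 bond forms while the C6' phenol is set free. The closest known reaction type is the classical synthesis of 4-hydroxy-2-pyranones from ketone enol ethers (or ketones) and malonyl chlorides or aryl malonates, in which a β,δ-diketo aryl ester cyclises with loss of a phenol; here the phenol is tethered, so the loss becomes a lactone-to-lactone ring switch. The driving force is formation of the conjugated, acidic 4-hydroxy-2-pyranone, held as its triethylammonium salt, which should make the switch irreversible. No stereocentre is created: the epimers of 15 converge because both carbons become sp2, and the (R) centre is not enolised because the medium is neutral to weakly basic and its ketone is deactivated by the ortho phenoxide. The step needs C- over O-acylation of 13 (secured by the silyl enol ether/ZnCl2 combination), reaction at the acyl chloride and not at the aryl lactone (secured by the higher electrophilicity of the chloride), and acylation of 13 rather than of the chelated, hindered 7-OH of a second molecule (secured by excess 13 and the absence of base in stage ii).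

**Compound list**

1 | benzene-1,3,5-triol (phloroglucinol) | Oc1cc(O)cc(O)c1 | starting material
2 | (2R)-2-methylbutanoic acid | CC[C@@H](C)C(=O)O | starting material
3 | (2R)-2-methylbutanoyl chloride | CC[C@@H](C)C(Cl)=O | intermediate (not isolated)
4 | (2R)-2-methyl-1-(2,4,6-trihydroxyphenyl)butan-1-one | CC[C@@H](C)C(=O)c1c(O)cc(O)cc1O | intermediate
5 | (2R)-1-(2,6-dihydroxy-4-methoxyphenyl)-2-methylbutan-1-one | CC[C@@H](C)C(=O)c1c(O)cc(OC)cc1O | intermediate
6 | N-{2,4-dihydroxy-6-methoxy-3-[(2R)-2-methylbutanoyl]benzylidene}-N-methylmethanaminium chloride | CC[C@@H](C)C(=O)c1c(O)cc(OC)c(C=[N+](C)C)c1O.[Cl-] | intermediate (not isolated)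
7 | 2,4-dihydroxy-6-methoxy-3-[(2R)-2-methylbutanoyl]benzaldehyde | CC[C@@H](C)C(=O)c1c(O)cc(OC)c(C=O)c1O | intermediate
8 | 2,2-dimethyl-1,3-dioxane-4,6-dione (Meldrum's acid) | CC1(C)OC(=O)CC(=O)O1 | starting material
9 | 5-{2,4-dihydroxy-6-methoxy-3-[(2R)-2-methylbutanoyl]benzylidene}-2,2-dimethyl-1,3-dioxane-4,6-dione | CC[C@@H](C)C(=O)c1c(O)cc(OC)c(C=C2C(=O)OC(C)(C)OC2=O)c1O | intermediate (not isolated)
10 | 7-hydroxy-5-methoxy-8-[(2R)-2-methylbutanoyl]-2-oxo-2H-chromene-3-carboxylic acid | CC[C@@H](C)C(=O)c1c(O)cc(OC)c2C=C(C(=O)O)C(=O)Oc12 | intermediate
11 | (3RS)-7-hydroxy-5-methoxy-8-[(2R)-2-methylbutanoyl]-2-oxo-3,4-dihydro-2H-chromene-3-carboxylic acid (both C3 epimers) | CC[C@@H](C)C(=O)c1c(O)cc(OC)c2CC(C(=O)O)C(=O)Oc12 | intermediate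
12 | pentan-3-one | CCC(=O)CC | starting material
13 | (Z)-trimethyl(pent-2-en-3-yloxy)silane | C/C=C(/CC)O[Si](C)(C)C | intermediate
14 | 7-hydroxy-5-methoxy-8-[(2R)-2-methylbutanoyl]-2-oxo-3,4-dihydro-2H-chromene-3-carbonyl chloride (both C3 epimers) | CC[C@@H](C)C(=O)c1c(O)cc(OC)c2CC(C(Cl)=O)C(=O)Oc12 | intermediate (not isolated)
15 | 7-hydroxy-5-methoxy-8-[(2R)-2-methylbutanoyl]-3-(2-methyl-3-oxopentanoyl)-3,4-dihydro-2H-chromen-2-one (mixture of epimers at C3 and at the side-chain methine) | CC[C@@H](C)C(=O)c1c(O)cc(OC)c2CC(C(=O)C(C)C(=O)CC)C(=O)Oc12 | intermediate (not isolated)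
16 | 6-ethyl-4-hydroxy-3-{2,4-dihydroxy-6-methoxy-3-[(2R)-2-methylbutanoyl]benzyl}-5-methyl-2H-pyran-2-one | CCc1oc(=O)c(Cc2c(OC)cc(O)c(C(=O)[C@H](C)CC)c2O)c(O)c1C | target

**Step count and risks**

Total steps: 7. Longest linear sequence: 6 (steps 1–5 and 7; step 6 is a one-step side branch).

Step 7 (key step). The most likely failure is that 14 loses HCl to its acylketene faster than 13 is C-acylated, and that this ketene dimerises or is captured by phenolic oxygen of a second molecule (oligo-esterification). O-acylation of 13 or a sluggish ring switch of a zinc-chelated 15 are further possibilities. Fallback, known chemistry, setting out from 7 and 13 and returning at 16: 13 is condensed with malonyl dichloride (Et2O, −78 °C→rt) to 6-ethyl-4-hydroxy-5-methyl-2H-pyran-2-one F1 (the same compound as A1). Then 7, F1 and Hantzsch ester with catalytic L-proline (CH2Cl2–EtOH, rt) undergo a three-component reductive Knoevenagel alkylation. The arylidene-pyrandione F2 is reduced in situ by hydride transfer before a second nucleophile can add, which should give 16 directly.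

Step 1. Partial racemisation is the main concern, by ketene formation from 3 or by enolisation of the aluminium-chelated ketone during a slow acylation. Fallback, setting out from 2 and returning at 5: 2 is converted (CDI, MeNHOMe·HCl) to the Weinreb amide (2R)-N-methoxy-N,2-dimethylbutanamide F3. Commercial 5-methoxybenzene-1,3-diol is protected (MOMCl, i-Pr2NEt) as 1-methoxy-3,5-bis(methoxymethoxy)benzene F4. F4 is lithiated between the two MOM ethers (n-BuLi, THF, 0 °C, directed ortho-metalation) and acylated with F3 to (2R)-1-[4-methoxy-2,6-bis(methoxymethoxy)phenyl]-2-methylbutan-1-one F5. Mild acidolysis (HCl, MeOH, rt) then gives 5. No Lewis acid is involved, and the ketone is released only on quench from a chelated tetrahedral intermediate. This entry also makes the selective mono-methylation of step 2 unnecessary.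

Step 3. Competing attack of the chloroiminium reagent at the phenol oxygens or at the ketone enol (chromanone-type closure, which would destroy the stereocentre), or a second formylation, could erode the yield. Fallback, setting out from 5 and returning at 11: a trimolecular condensation of 5, aqueous formaldehyde and 8 with catalytic L-proline (MeCN, rt→40 °C). The C-alkylation adduct 5-{2,4-dihydroxy-6-methoxy-3-[(2R)-2-methylbutanoyl]benzyl}-2,2-dimethyl-1,3-dioxane-4,6-dione F6 should lactonise through its ortho hydroxyl with loss of acetone to give 11, bypassing 7 and 10.

Step 5. Over-reduction (hydrogenolysis of the benzylic aryl ketone) or slow uptake at the hindered, chelated substrate could interfere, as could partial decarboxylation of the malonic half-ester on work-up. Fallback, setting out from 10 and returning at 15 (and from there at 16 as in step 7): the order is changed. 10 is converted ((COCl)2, cat. DMF) to 7-hydroxy-5-methoxy-8-[(2R)-2-methylbutanoyl]-2-oxo-2H-chromene-3-carbonyl chloride F7, which has no α-hydrogen and cannot form a ketene. F7 acylates 13 (ZnCl2) to 7-hydroxy-5-methoxy-8-[(2R)-2-methylbutanoyl]-3-(2-methyl-3-oxopentanoyl)-2H-chromen-2-one F8. The strongly electrophilic C3=C4 bond of this 3-acylcoumarin is then reduced by conjugate hydride transfer from Hantzsch ester (no metal, no H2) to give 15, which is ring-switched with Et3N.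

**Further compounds**

F1 | step 7 | 6-ethyl-4-hydroxy-5-methyl-2H-pyran-2-one (identical with A1) | CCc1oc(=O)cc(O)c1C
F2 | step 7 | 3-{2,4-dihydroxy-6-methoxy-3-[(2R)-2-methylbutanoyl]benzylidene}-6-ethyl-5-methyl-2H-pyran-2,4(3H)-dione (not isolated) | CCC1=C(C)C(=O)C(=Cc2c(OC)cc(O)c(C(=O)[C@H](C)CC)c2O)C(=O)O1
F3 | step 1 | (2R)-N-methoxy-N,2-dimethylbutanamide | CC[C@@H](C)C(=O)N(C)OC
F4 | step 1 | 1-methoxy-3,5-bis(methoxymethoxy)benzene | COCOc1cc(OC)cc(OCOC)c1
F5 | step 1 | (2R)-1-[4-methoxy-2,6-bis(methoxymethoxy)phenyl]-2-methylbutan-1-one | CC[C@@H](C)C(=O)c1c(OCOC)cc(OC)cc1OCOC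
F6 | step 3 | 5-{2,4-dihydroxy-6-methoxy-3-[(2R)-2-methylbutanoyl]benzyl}-2,2-dimethyl-1,3-dioxane-4,6-dione (not isolated) | CC[C@@H](C)C(=O)c1c(O)cc(OC)c(CC2C(=O)OC(C)(C)OC2=O)c1O
F7 | step 5 | 7-hydroxy-5-methoxy-8-[(2R)-2-methylbutanoyl]-2-oxo-2H-chromene-3-carbonyl chloride | CC[C@@H](C)C(=O)c1c(O)cc(OC)c2C=C(C(Cl)=O)C(=O)Oc12
F8 | step 5 | 7-hydroxy-5-methoxy-8-[(2R)-2-methylbutanoyl]-3-(2-methyl-3-oxopentanoyl)-2H-chromen-2-one | CC[C@@H](C)C(=O)c1c(O)cc(OC)c2C=C(C(=O)C(C)C(=O)CC)C(=O)Oc12
A1 | alternative 1 | 6-ethyl-4-hydroxy-5-methyl-2H-pyran-2-one | CCc1oc(=O)cc(O)c1C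
A2 | alternative 1 | 6-ethyl-5-methyl-3-methylidene-2H-pyran-2,4(3H)-dione | CCC1=C(C)C(=O)C(=C)C(=O)O1
A3 | alternative 1 | 3,3'-methylenebis(6-ethyl-4-hydroxy-5-methyl-2H-pyran-2-one) | CCc1oc(=O)c(Cc2c(O)c(C)c(CC)oc2=O)c(O)c1C
A4 | alternative 2 | (2R)-1-(2,6-dihydroxy-4-methoxy-3-methylphenyl)-2-methylbutan-1-one | CC[C@@H](C)C(=O)c1c(O)cc(OC)c(C)c1O
A5 | alternative 2 | 3-hydroxy-5-methoxy-2-[(2R)-2-methylbutanoyl]-6-methylidenecyclohexa-2,4-dien-1-one (ortho-quinone methide) | CC[C@@H](C)C(=O)C1=C(O)C=C(OC)C(=C)C1=O
A6 | alternative 3 | 3-(2,4-dihydroxy-6-methoxybenzyl)-6-ethyl-4-hydroxy-5-methyl-2H-pyran-2-one | CCc1oc(=O)c(Cc2c(OC)cc(O)cc2O)c(O)c1C
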